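The carbocycle is numbered C1–C10: C2 is the hemiketal carbon (oxygen bridge to C5), C4=C15H2, the lactone is O6–C12(=O)–C11(=C13H2)–C7, the tiglate sits on O8, C10=C14H2, and each oxygen takes the number of its carbon.
Retrosynthesis cuts, in order: the O8 tigloyl group and the C2 OH/OMe exchange, C11=C13 (Mannich/elimination), the ring bond C7–C8, C7=C11 (metathesis), C6–C7 (vinyl addition), C4=C15 (Wittig) and C1–C2 (allyl anion plus lactone).
Enabling feature: in the trans γ-lactone (C6, C7, C11, C12, O6) C7 is the β-carbon of a butenolide whose γ-carbon C6 is stereogenic, and C7 is bonded to carbinol carbon C8, so a reductive aldehyde–enoate coupling makes C7–C8 and both stereocentres at once.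
Forward order: the oxolane ring (O5, C2–C5) is the furanose ring of 2-deoxy-D-ribose; the C1/C10/C9/C8 chain is added at C2, the butenolide is built on C6, and the ten-membered carbocycle is closed last by cathodic C7–C8 coupling.
Stereochemistry: C5 is C4 of the sugar; C2 is the ketal anomer with the C1 chain cis to C6; C6 comes from chelation-controlled vinyl addition; C7 from attack anti to the C6 substituent; C8 from the geometry of the ring closure.
Key step: step 16

Assumption: in acidic methanol the two C2 anomers of the methyl ketal interconvert, so the anomer that is not needed can be returned to the conditions of step 6.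
Assumption: the hemiketal drawn is the resting form of the C2 ketone/O5 alcohol pair, so hydrolysis of the bridged methyl ketal stops at the target.
Abbreviations: TBDPS = tert-butyldiphenylsilyl, TES = triethylsilyl, PMB = 4-methoxybenzyl. Oxolane locants are chosen to coincide with the target numbering.

Step 1
Reactants: 1 2-deoxy-D-ribose
Product: 2 2-deoxy-D-ribono-1,4-lactone
Conditions: Br2, H2O, rt
Reagents that add atoms: none
Why: Bromine-water oxidation of the aldose hemiacetal gives the aldonic acid, which lactonizes to the five-membered lactone, and the two sugar stereocentres (later C4 and C5) are not touched.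

Step 2
Reactants: 2 2-deoxy-D-ribono-1,4-lactone
Product: 4 5-O-TBDPS-3-O-TES-2-deoxy-D-ribono-1,4-lactone, via 5-O-TBDPS lactone 3 (not isolated)
Conditions: TBDPSCl, imidazole, DMF, 0 °C; then TESCl, rt
Reagents that add atoms: tert-butyl(chloro)diphenylsilane, CC(C)(C)[Si](Cl)(c1ccccc1)c1ccccc1; chlorotriethylsilane, CC[Si](Cl)(CC)CC
Why: Silylation with imidazole as base, in which the bulky TBDPSCl reacts only at the primary hydroxyl at 0 °C and TESCl then caps the secondary hydroxyl with a group that acidic methanol removes in step 6.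

Step 3
Reactants: 5 3-methylbut-3-en-1-ol
Product: 7 3-[(tributylstannyl)methyl]but-3-en-1-ol, via dilithio alkoxide 6 (not isolated)
Conditions: n-BuLi (2.2 equiv), TMEDA, Et2O, 0 °C to rt; then Bu3SnCl, −78 °C; aq. NH4Cl
Reagents that add atoms: tributyltin chloride (Bu3SnCl), CCCC[Sn](Cl)(CCCC)CCCC
Why: Alkoxide-directed allylic lithiation of the methyl group gives the dianion, whose carbanion end is trapped at tin far faster than the alkoxide end (stannylation of an allyl anion).

Step 4
Reactants: 7 3-[(tributylstannyl)methyl]but-3-en-1-ol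
Product: 8 tributyl{2-[2-(4-methoxybenzyloxy)ethyl]prop-2-en-1-yl}stannane
Conditions: NaH, 4-MeOC6H4CH2Cl, Bu4NI (cat.), THF/DMF, 0 °C to rt
Reagents that add atoms: 4-methoxybenzyl chloride, COc1ccc(CCl)cc1
Why: Williamson etherification under basic conditions, which the acid-sensitive allylstannane tolerates, installs an O8 group that survives fluoride, organometallics and metathesis and is later removed oxidatively.

Step 5
Reactants: 8 tributyl{2-[2-(4-methoxybenzyloxy)ethyl]prop-2-en-1-yl}stannane; 4 5-O-TBDPS-3-O-TES-2-deoxy-D-ribono-1,4-lactone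
Product: 10 C2 hemiketal (4S,5R)-2-[4-(PMB-oxy)-2-methylidenebutyl]-5-(TBDPS-oxymethyl)-4-(TES-oxy)oxolan-2-ol as both C2 anomers, via allyllithium 9 (not isolated)
Conditions: 8, n-BuLi, THF, −78 °C; then 4, −78 °C; aq. NH4Cl
Reagents that add atoms: none
Why: Tin–lithium exchange gives the 2-substituted allyllithium, and its 1,2-addition to the γ-lactone stops at the lithium salt of the cyclic hemiketal at −78 °C so that only one equivalent adds, the C2 centre staying unfixed because the hemiketal anomers interconvert.

Step 6
Reactants: 10 C2 hemiketal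
Product: 11 (2S,4S,5R)-2-methoxy-2-[4-(PMB-oxy)-2-methylidenebutyl]-5-(TBDPS-oxymethyl)oxolan-4-ol
Conditions: PPTS (cat.), MeOH, rt
Reagents that add atoms: methanol, CO
Why: Acid-catalysed ketalization through the cyclic oxocarbenium ion (Fischer glycosidation type) with methanolysis of the labile TES ether in the same operation, C2 forming reversibly so that the 2S anomer (methoxy cis to O4, C1 chain cis to C6) is separated and the 2R anomer is equilibrated again under the same conditions.

Step 7
Reactants: 11 methyl ketal alcohol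
Product: 12 (2S,5R)-2-methoxy-2-[4-(PMB-oxy)-2-methylidenebutyl]-5-(TBDPS-oxymethyl)oxolan-4-one
Conditions: Dess–Martin periodinane, pyridine, CH2Cl2, 0 °C
Reagents that add atoms: none
Why: Dess–Martin oxidation of the secondary alcohol under buffered, non-basic conditions, which avoids β-elimination of methoxide from C2 and epimerization at C5 in the ketone formed.

Step 8
Reactants: 12 C4 ketone
Product: 13 (2S,5S)-2-methoxy-4-methylidene-2-[4-(PMB-oxy)-2-methylidenebutyl]-5-(TBDPS-oxymethyl)oxolane
Conditions: Ph3PCH3Br, KOtBu, THF, 0 °C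
Reagents that add atoms: methyltriphenylphosphonium bromide, C[P+](c1ccccc1)(c1ccccc1)c1ccccc1.[Br-]
Why: Wittig methylenation with the non-stabilized ylide at low temperature, where addition to the ketone is faster than its enolization, as in the methylenation of furanos-3-uloses.

Step 9
Reactants: 13 4-methylidene silyl ether
Product: 14 C6 alcohol [(2S,5S)-2-methoxy-4-methylidene-2-[4-(PMB-oxy)-2-methylidenebutyl]oxolan-5-yl]methanol
Conditions: Bu4NF, THF, 0 °C
Reagents that add atoms: none
Why: Fluoride cleavage of the silyl ether, driven by the Si–F bond, to which the PMB ether, the ketal and both alkenes are inert.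

Step 10
Reactants: 14 C6 alcohol
Product: 15 C6 aldehyde (2S,5S)-2-methoxy-4-methylidene-2-[4-(PMB-oxy)-2-methylidenebutyl]oxolane-5-carbaldehyde
Conditions: Dess–Martin periodinane, pyridine, CH2Cl2, 0 °C; used crude
Reagents that add atoms: none
Why: Dess–Martin oxidation gives the α-alkoxy aldehyde without base, so that the allylic C5–H is not enolized, and the aldehyde is used at once.

Step 11
Reactants: 15 C6 aldehyde
Product: 16 (6S)-1-[(2S,5S)-2-methoxy-4-methylidene-2-[4-(PMB-oxy)-2-methylidenebutyl]oxolan-5-yl]prop-2-en-1-ol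
Conditions: CH2=CHMgBr, MgBr2·OEt2, CH2Cl2, −78 °C; aq. NH4Cl
Reagents that add atoms: vinylmagnesium bromide, C=C[Mg]Br
Why: Chelation-controlled Grignard addition, in which magnesium bridges the aldehyde oxygen and ring oxygen O5 and the vinyl group adds to the face of the five-membered chelate that carries H5, which gives the 5,6-threo (6S) carbinol.

Step 12
Reactants: 16 C6 allylic alcohol; 17 acryloyl chloride
Product: 18 acrylate ester of 16 at O6
Conditions: iPr2NEt, CH2Cl2, 0 °C
Reagents that add atoms: none
Why: Acylation of the secondary allylic alcohol with the acid chloride and a hindered amine base (esterification), with no change at C6.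

Step 13
Reactants: 18 acrylate
Product: 19 (5S)-5-[(2S,5S)-2-methoxy-4-methylidene-2-[4-(PMB-oxy)-2-methylidenebutyl]oxolan-5-yl]furan-2(5H)-one
Conditions: second-generation Grubbs catalyst RuCl2(=CHPh)(PCy3)(H2IMes) (cat.), CH2Cl2, 40 °C
Reagents that add atoms: none
Why: Ring-closing metathesis, in which the ruthenium carbene forms at the monosubstituted C7 vinyl group and closes onto the acrylate to the five-membered butenolide with loss of ethene, while the two 1,1-disubstituted methylidene groups react far more slowly.

Step 14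
Reactants: 19 butenolide PMB ether
Product: 20 (5S)-5-[(2S,5S)-2-(4-hydroxy-2-methylidenebutyl)-2-methoxy-4-methylidene-oxolan-5-yl]furan-2(5H)-one
Conditions: DDQ, CH2Cl2/pH 7 phosphate buffer, 0 °C
Reagents that add atoms: none
Why: Oxidative cleavage of the PMB ether by DDQ through the benzylic oxocarbenium ion, with the neutral buffer keeping the freed O8–H from exchanging into the C2 ketal.

Step 15
Reactants: 20 C8 alcohol
Product: 21 C8 aldehyde 4-[(2S,5S)-2-methoxy-4-methylidene-5-[(2S)-5-oxo-2,5-dihydrofuran-2-yl]oxolan-2-yl]-3-methylidenebutanal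
Conditions: Dess–Martin periodinane, pyridine, CH2Cl2, 0 °C; used at once
Reagents that add atoms: none
Why: Dess–Martin oxidation of the homoallylic alcohol under pyridine buffering gives the β,γ-unsaturated aldehyde without migration of C10=C14, and it is taken into the electrolysis without storage.

Step 16
Reactants: 21 C8 aldehyde
Product: 22 tricyclic alcohol (2S,5S,6S,7R,8S): C1–C10 carbocycle with the 2,5-oxygen bridge, 2-OMe, 4- and 10-methylidene, trans γ-lactone O6–C12(=O)–C11H2–C7 and 8-OH
Conditions: divided cell, glassy-carbon cathode, potential held at the foot of the first reduction wave of 21, Et4NOTs (0.1 M), CH2(CO2Me)2 (3 equiv), DMF, 0 °C, 21 added slowly (≤2 mM)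
Reagents that add atoms: none
Why: Proposed new method: one-electron reduction of the butenolide at the cathode gives a radical anion with spin and charge at C7, which bonds to the nearby aldehyde carbon C8, and a second electron plus two protons from dimethyl malonate then give the saturated lactone (C11H2) and the C8 alcohol. The closest known reaction types are the electroreductive cyclization of aldehyde-tethered enoates to five- and six-membered rings and the cathodic hydrocoupling of aldehydes with acrylates, neither of which has been shown for a ten-membered ring. The carbocycle closes in a 10-exo-trig mode with respect to C7=C11, helped by the cis-2,5-disubstituted oxolane ketal, which turns the C1 chain back over the butenolide. C7 is set by approach anti to the C5 ring substituent at the C6 stereocentre, which gives the trans lactone (7R). C8 is set by the tether, which places C9 anti to C11 and leaves room only for hydrogen under the lactone ring, so that O8 points outward (8S). The step needs ring closure to outrun plain two-electron reduction and hydrodimerization of the butenolide, which slow addition at high dilution and the controlled potential should secure, and it needs a medium that never becomes strongly basic, which the malonate buffer should secure, so that C10=C14 does not move into conjugation with the aldehyde and the C8 alkoxide is protonated before it can attack the lactone.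

Step 17
Reactants: 22 tricyclic alcohol
Product: 23 O8-TES ether of 22
Conditions: TESCl, imidazole, DMF, rt
Reagents that add atoms: chlorotriethylsilane, CC[Si](Cl)(CC)CC
Why: Silylation of the secondary alcohol with imidazole as a weak base masks O8 so that no C8 alkoxide can open the lactone during the enolate step.

Step 18
Reactants: 23 O8-TES ether
Product: 25 11-(dimethylaminomethyl) lactone (C11 epimers), via lithium enolate 24 (not isolated)
Conditions: LiN(iPr)2, THF, −78 °C; then CH2=NMe2+ I−, −78 to 0 °C
Reagents that add atoms: Eschenmoser's salt (N,N-dimethylmethylideneammonium iodide), C=[N+](C)C.[I-]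
Why: Mannich reaction of the kinetic lithium enolate of the lactone with Eschenmoser's salt places the aminomethyl group on C11, whose configuration is of no consequence because C11 becomes sp2 in step 19.

Step 19
Reactants: 25 Mannich base
Product: 27 α-methylene lactone O8-TES ether, via ammonium iodide 26 (not isolated)
Conditions: MeI, THF, rt; then aq. NaHCO3, EtOAc, rt
Reagents that add atoms: none
Why: Exhaustive N-methylation makes trimethylamine a leaving group, and mild base then effects E1cB (Hofmann-type) elimination to the exocyclic C11=C13 double bond conjugated with the lactone.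

Step 20
Reactants: 27 α-methylene lactone O8-TES ether
Product: 28 α-methylene lactone alcohol (2S,5S,6S,7R,8S), the 11(13)-methylidene analogue of 22
Conditions: HF·pyridine, pyridine, THF, 0 °C
Reagents that add atoms: none
Why: Fluoride cleavage of the TES ether under buffered acidic conditions releases O8 as the alcohol and never as an alkoxide that could translactonize or add to the methylene lactone.

Step 21
Reactants: 28 α-methylene lactone alcohol; 29 tiglic acid
Product: 31 O8 tiglate methyl ketal, via mixed anhydride 30 (not isolated)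
Conditions: 29, 2,4,6-Cl3C6H2COCl, Et3N, toluene, rt; then 28, DMAP, rt
Reagents that add atoms: none
Why: Yamaguchi esterification, in which tiglic acid is activated as the mixed anhydride and transferred by DMAP to the hindered O8 with retention at C8 and without change of the E double bond.

Step 22
Reactants: 31 O8 tiglate methyl ketal
Product: 32 CNP0307443.2
Conditions: PPTS, acetone/H2O (4:1), rt
Reagents that add atoms: water, O
Why: Acid-catalysed ketal hydrolysis, in which methanol leaves C2 through the oxocarbenium ion or the open hydroxy ketone and water is captured, the bridged ring allowing only the 2S hemiketal.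

Compound list
1 | 2-deoxy-D-ribose | C(C=O)[C@@H]([C@@H](CO)O)O | starting material
2 | 2-deoxy-D-ribono-1,4-lactone, (4S,5R)-4-hydroxy-5-(hydroxymethyl)oxolan-2-one | O=C1C[C@H](O)[C@H](O1)CO | intermediate
3 | 5-O-TBDPS-2-deoxy-D-ribono-1,4-lactone | O=C1C[C@H](O)[C@H](O1)CO[Si](c1ccccc1)(c1ccccc1)C(C)(C)C | intermediate (not isolated)
4 | 5-O-TBDPS-3-O-TES-2-deoxy-D-ribono-1,4-lactone | O=C1C[C@H](O[Si](CC)(CC)CC)[C@H](O1)CO[Si](c1ccccc1)(c1ccccc1)C(C)(C)C | intermediate
5 | 3-methylbut-3-en-1-ol | CC(=C)CCO | starting material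
6 | lithium 3-(lithiomethyl)but-3-en-1-olate | [Li]CC(=C)CCO[Li] | intermediate (not isolated)
7 | 3-[(tributylstannyl)methyl]but-3-en-1-ol | CCCC[Sn](CCCC)(CCCC)CC(=C)CCO | intermediate
8 | tributyl{2-[2-(4-methoxybenzyloxy)ethyl]prop-2-en-1-yl}stannane | CCCC[Sn](CCCC)(CCCC)CC(=C)CCOCc1ccc(OC)cc1 | intermediate
9 | {2-[2-(4-methoxybenzyloxy)ethyl]prop-2-en-1-yl}lithium | [Li]CC(=C)CCOCc1ccc(OC)cc1 | intermediate (not isolated)
10 | (4S,5R)-2-[4-(PMB-oxy)-2-methylidenebutyl]-5-(TBDPS-oxymethyl)-4-(TES-oxy)oxolan-2-ol, both C2 anomers | COc1ccc(cc1)COCCC(=C)CC1(O)C[C@H](O[Si](CC)(CC)CC)[C@H](O1)CO[Si](c1ccccc1)(c1ccccc1)C(C)(C)C | intermediate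
11 | (2S,4S,5R)-2-methoxy-2-[4-(PMB-oxy)-2-methylidenebutyl]-5-(TBDPS-oxymethyl)oxolan-4-ol | COc1ccc(cc1)COCCC(=C)C[C@@]1(OC)C[C@H](O)[C@H](O1)CO[Si](c1ccccc1)(c1ccccc1)C(C)(C)C | intermediate
12 | (2S,5R)-2-methoxy-2-[4-(PMB-oxy)-2-methylidenebutyl]-5-(TBDPS-oxymethyl)oxolan-4-one | COc1ccc(cc1)COCCC(=C)C[C@@]1(OC)CC(=O)[C@H](O1)CO[Si](c1ccccc1)(c1ccccc1)C(C)(C)C | intermediate
13 | (2S,5S)-2-methoxy-4-methylidene-2-[4-(PMB-oxy)-2-methylidenebutyl]-5-(TBDPS-oxymethyl)oxolane | COc1ccc(cc1)COCCC(=C)C[C@@]1(OC)CC(=C)[C@H](O1)CO[Si](c1ccccc1)(c1ccccc1)C(C)(C)C | intermediate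
14 | [(2S,5S)-2-methoxy-4-methylidene-2-[4-(PMB-oxy)-2-methylidenebutyl]oxolan-5-yl]methanol | COc1ccc(cc1)COCCC(=C)C[C@@]1(OC)CC(=C)[C@H](O1)CO | intermediate
15 | (2S,5S)-2-methoxy-4-methylidene-2-[4-(PMB-oxy)-2-methylidenebutyl]oxolane-5-carbaldehyde | COc1ccc(cc1)COCCC(=C)C[C@@]1(OC)CC(=C)[C@H](O1)C=O | intermediate
16 | (6S)-1-[(2S,5S)-2-methoxy-4-methylidene-2-[4-(PMB-oxy)-2-methylidenebutyl]oxolan-5-yl]prop-2-en-1-ol | COc1ccc(cc1)COCCC(=C)C[C@@]1(OC)CC(=C)[C@H](O1)[C@@H](O)C=C | intermediate
17 | acryloyl chloride | C=CC(=O)Cl | starting material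
18 | O6 acrylate of 16 | COc1ccc(cc1)COCCC(=C)C[C@@]1(OC)CC(=C)[C@H](O1)[C@@H](OC(=O)C=C)C=C | intermediate
19 | (5S)-5-[(2S,5S)-2-methoxy-4-methylidene-2-[4-(PMB-oxy)-2-methylidenebutyl]oxolan-5-yl]furan-2(5H)-one | COc1ccc(cc1)COCCC(=C)C[C@@]1(OC)CC(=C)[C@H](O1)[C@H]1OC(=O)C=C1 | intermediate
20 | (5S)-5-[(2S,5S)-2-(4-hydroxy-2-methylidenebutyl)-2-methoxy-4-methylidene-oxolan-5-yl]furan-2(5H)-one | OCCC(=C)C[C@@]1(OC)CC(=C)[C@H](O1)[C@H]1OC(=O)C=C1 | intermediate
21 | 4-[(2S,5S)-2-methoxy-4-methylidene-5-[(2S)-5-oxo-2,5-dihydrofuran-2-yl]oxolan-2-yl]-3-methylidenebutanal | O=CCC(=C)C[C@@]1(OC)CC(=C)[C@H](O1)[C@H]1OC(=O)C=C1 | intermediate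
22 | tricyclic alcohol (2S,5S,6S,7R,8S): 2,5-oxygen-bridged C1–C10 carbocycle, 2-OMe, 4,10-bis(methylidene), trans lactone with C11H2, 8-OH | C=C1C[C@H](O)[C@H]2CC(=O)O[C@@H]2[C@H]2O[C@@](OC)(C1)CC2=C | intermediate
23 | O8-TES ether of 22 | C=C1C[C@H](O[Si](CC)(CC)CC)[C@H]2CC(=O)O[C@@H]2[C@H]2O[C@@](OC)(C1)CC2=C | intermediate
24 | lithium enolate of 23 (C11=C12–OLi) | C=C1C[C@H](O[Si](CC)(CC)CC)[C@H]2C=C(O[Li])O[C@@H]2[C@H]2O[C@@](OC)(C1)CC2=C | intermediate (not isolated)
25 | 11-(dimethylaminomethyl) derivative of 23, C11 epimers | C=C1C[C@H](O[Si](CC)(CC)CC)[C@H]2C(CN(C)C)C(=O)O[C@@H]2[C@H]2O[C@@](OC)(C1)CC2=C | intermediate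
26 | 11-(trimethylammoniomethyl) iodide of 23 | C=C1C[C@H](O[Si](CC)(CC)CC)[C@H]2C(C[N+](C)(C)C)C(=O)O[C@@H]2[C@H]2O[C@@](OC)(C1)CC2=C.[I-] | intermediate (not isolated)
27 | 11(13)-methylidene lactone, O8-TES ether | C=C1C[C@H](O[Si](CC)(CC)CC)[C@H]2C(=C)C(=O)O[C@@H]2[C@H]2O[C@@](OC)(C1)CC2=C | intermediate
28 | 11(13)-methylidene lactone, 8-OH, 2-OMe (2S,5S,6S,7R,8S) | C=C1C[C@H](O)[C@H]2C(=C)C(=O)O[C@@H]2[C@H]2O[C@@](OC)(C1)CC2=C | intermediate
29 | tiglic acid, (E)-2-methylbut-2-enoic acid | C/C=C(\C)C(=O)O | starting material
30 | tiglic 2,4,6-trichlorobenzoic anhydride | C/C=C(\C)C(=O)OC(=O)c1c(Cl)cc(Cl)cc1Cl | intermediate (not isolated)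
31 | O8 tiglate of 28 (methyl ketal of the target) | C=C1C[C@H](OC(=O)/C(C)=C/C)[C@H]2C(=C)C(=O)O[C@@H]2[C@H]2O[C@@](OC)(C1)CC2=C | intermediate
32 | CNP0307443.2 (2S,5S,6S,7R,8S) | C=C1C[C@H](OC(=O)/C(C)=C/C)[C@H]2C(=C)C(=O)O[C@@H]2[C@H]2O[C@@](O)(C1)CC2=C | target

Total steps: 22. Longest linear sequence: 20 steps (steps 1, 2 and 5–22 from 2-deoxy-D-ribose; the branch through steps 3 and 4 is equally long).

Steps most likely to fail

Step 16. The ten-membered closure may lose to faster processes: two-electron reduction of the butenolide or the aldehyde without C–C bond formation, intermolecular hydrodimerization, or base-induced migration of C10=C14 into conjugation with the aldehyde followed by reduction of the enal. In that case the C7–C8 bond would be made by an intramolecular Nozaki–Hiyama allylation, a known way to close ten-membered rings onto α-methylene lactones. The fallback sets out from acrylate 18. A Morita–Baylis–Hillman reaction with aqueous formaldehyde (DABCO, dioxane/H2O) should give the 2-(hydroxymethyl)acrylate F1. Ring-closing metathesis (second-generation Grubbs catalyst, toluene, 80 °C) should give the 3-(hydroxymethyl)butenolide F2, and Appel bromination (CBr4, PPh3, CH2Cl2) the 3-(bromomethyl)butenolide F3. DDQ under buffer should then give the C8 alcohol F4, and Dess–Martin oxidation the bromo aldehyde F5. CrCl2 in THF at high dilution converts the allylic bromide into an allylchromium species that attacks C8 through C7, anti to the C6 substituent, with transposition of the double bond to C11=C13. The route is rejoined at alcohol 28, and steps 16–20 are bypassed.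

Step 11. Facial selectivity may be poor if ring oxygen O5, flanked by the ketal, binds magnesium weakly, so that the open transition state competes and the 6R carbinol forms. The fallback turns this into the working mode. From aldehyde 15, vinylmagnesium bromide in THF without MgBr2 should favour the non-chelated (Felkin–Anh) addition and give the (6R)-allylic alcohol F6. Mitsunobu esterification of F6 with acrylic acid (PPh3, DIAD, THF, 0 °C) inverts C6 and delivers acrylate 18 directly, where the route is rejoined.

Step 8. The ylide may act as a base on the C4 ketone, which would epimerize C5 or expel methoxide from C2 by β-elimination. The fallback replaces the one-step olefination by a Peterson sequence with a non-basic nucleophile. From ketone 12, Me3SiCH2MgCl with CeCl3 in THF at −78 °C should add to the carbonyl and give the β-hydroxysilane F7 (either C4 epimer). KH in THF then effects syn elimination of silanolate and gives the methylidene compound 13, where the route is rejoined.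

Further compounds
F1 | step 16 | O6 2-(hydroxymethyl)acrylate of 16 | COc1ccc(cc1)COCCC(=C)C[C@@]1(OC)CC(=C)[C@H](O1)[C@@H](OC(=O)C(=C)CO)C=C
F2 | step 16 | (5S)-3-(hydroxymethyl)-5-[(2S,5S)-2-methoxy-4-methylidene-2-[4-(PMB-oxy)-2-methylidenebutyl]oxolan-5-yl]furan-2(5H)-one | COc1ccc(cc1)COCCC(=C)C[C@@]1(OC)CC(=C)[C@H](O1)[C@H]1OC(=O)C(CO)=C1
F3 | step 16 | 3-(bromomethyl) analogue of F2 | COc1ccc(cc1)COCCC(=C)C[C@@]1(OC)CC(=C)[C@H](O1)[C@H]1OC(=O)C(CBr)=C1
F4 | step 16 | 3-(bromomethyl)butenolide C8 alcohol | OCCC(=C)C[C@@]1(OC)CC(=C)[C@H](O1)[C@H]1OC(=O)C(CBr)=C1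
F5 | step 16 | 3-(bromomethyl)butenolide C8 aldehyde | O=CCC(=C)C[C@@]1(OC)CC(=C)[C@H](O1)[C@H]1OC(=O)C(CBr)=C1
F6 | step 11 | (6R)-1-[(2S,5S)-2-methoxy-4-methylidene-2-[4-(PMB-oxy)-2-methylidenebutyl]oxolan-5-yl]prop-2-en-1-ol | COc1ccc(cc1)COCCC(=C)C[C@@]1(OC)CC(=C)[C@H](O1)[C@H](O)C=C
F7 | step 8 | (2S,5R)-2-methoxy-2-[4-(PMB-oxy)-2-methylidenebutyl]-5-(TBDPS-oxymethyl)-4-[(trimethylsilyl)methyl]oxolan-4-ol, either C4 epimer | COc1ccc(cc1)COCCC(=C)C[C@@]1(OC)CC(O)(C[Si](C)(C)C)[C@H](O1)CO[Si](c1ccccc1)(c1ccccc1)C(C)(C)C
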